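The runs are simulated with made-up constants; scatter was added.

The amounts of side product in the violet and ochre runs were what I had to go on. Both runs took the same substrate portions, and c(capture agent) was 0.10 M in violet and 0.15 M in ochre.

all flasks: substrate 0.20 M (in portions, 4)

| charge | capture agent | remark | time |
|---|---|---|---|
| violet | 0.10 M | run made earlier; portions every 6.0 min |  |
| ochre | 0.15 M | run made earlier; portions every 6.0 min |  |
| flask | 0.200 M | the portions of substrate follow each other after 6.0 min, the first at the start | 30 min |

| run | time / min | side product / % | target / % | substrate / % |
|---|---|---|---|---|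
| violet | 3.00 | 0.9 | 0 | 20.8 |
| violet | 5.00 | 0 | 0.6 | 18.0 |
| violet | 8.00 | 0.7 | 1.2 | 35.8 |
| violet | 12.0 | 1.7 | 1.3 | 31.5 |
| violet | 20.0 | 5.5 | 4.5 | 59.7 |
| violet | 40.0 | 14.8 | 14.0 | 31.0 |
| ochre | 3.00 | 0.3 | 0 | 19.3 |
| ochre | 5.00 | 0 | 0.3 | 17.2 |
| ochre | 8.00 | 1.7 | 0.1 | 36.0 |
| ochre | 12.0 | 3.0 | 2.1 | 30.0 |
| ochre | 20.0 | 6.4 | 4.3 | 57.0 |
| ochre | 40.0 | 12.9 | 12.5 | 27.6 |

(readings scatter by 0.5 percentage points)

* amount of side product in percent of the substrate charged, at 3.0 min, 10 min, 20 min and 30 min

- percent here means substrate units held: one side product counts as two
- the numbers in the tables scatter with a standard deviation of 0.5 percentage points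
- steps under discussion: substrate <-> intermediate A; intermediate A -> intermediate B; intermediate B <-> target; substrate + intermediate A -> side product; capture agent + intermediate A -> trapped intermediate

I read the two side-product columns against each other, row by row. At 12.0 min, violet held 1.7% and ochre 3.0%; at 20.0 min, violet held 5.5% and ochre 6.4%. So ochre, with the richer capture charge, showed more side product in these rows, by gaps of 1.3 percentage points and 0.9 points against a scatter of 0.5 points in each reading. At 40.0 min the order turned: violet held 14.8%, more than the 12.9% in ochre. I took this last row, where the side-product readings stood highest, and from it read an apparent order in capture agent, the logarithm of the side-product ratio over the logarithm of the ratio of capture charges, with the sign dropped. This gave 0.339, which I called the capture lever; it is a reading from one row and carries that row's scatter.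

Then I reckoned the flask. A straight line between the last two ochre rows gave 9.65% at 30 min. In my reckoning, c(capture agent) of 0.200 M in the flask multiplied this by 0.907 through the lever, so I committed to 8.75%.

The forecast expected “a slightly lower curve than ochre” and gave 0.2%, 1.4%, 5.4% and 9%, its last value a little higher than mine.

The flask gave 0.187%, 1.26%, 5.09% and 9.23% at 3.0 min, 10 min, 20 min and 30 min.

    substrate ⇌ intermediate A (K = 0.250, k = 0.00360 /s)
    intermediate A → intermediate B (k = 0.00110 /s)
    intermediate B ⇌ target (K = 2.20, k = 0.00270 /s)
    substrate + intermediate A → side product (k = 0.00430 /M/s)
    capture agent + intermediate A → trapped intermediate (k = 0.0160 /M/s)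

The flask stood 0.48 points above my reckoning at 30 min, and its value, set against straight-line values drawn through the scattered readings at that time, gave a capture lever of 0.155 from ochre and 0.137 from violet, both lower than my reading. In the flask, substrate and intermediate A relaxed towards each other by their own step alone with a half-life of 0.642 min, both directions together, which is shorter than the half-life of intermediate A by the capture step alone at 15.1 min, 4.2 min.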